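Readings and results stem from a simulated flask for substances that don't exist, and the scatter is random.

**Missing partner.** If coupling partner met substrate in one direction and nothing else, the north run could not stall with 23% of its substrate unused, since it was charged 2.20 equivalents of partner. The reckoning here therefore assumes that partner also consumes itself, at second order in c(partner), and that a flask ends when partner has been used up.

| flask | substrate | coupling partner | remark | time |
|---|---|---|---|---|
| south-west | 0.050 M | 0.061 M | run made earlier |  |
| north | 0.050 M | 0.11 M | run made earlier |  |
| beta | 0.050 M | 0.0750 M |  | 25 min |
| delta | 0.050 M | 0.150 M |  | 25 min |

| run | time / min | product / % | intermediate / % | substrate / % |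
|---|---|---|---|---|
| south-west | 1.00 | 32 | 2 | 68 |
| south-west | 2.50 | 45 | 1 | 57 |
| south-west | 5.00 | 57 | 0 | 44 |
| south-west | 12.0 | 63 | 2 | 38 |
| north | 1.50 | 53 | 3 | 44 |
| north | 4.00 | 70 | 1 | 34 |
| north | 8.00 | 72 | 1 | 25 |
| north | 12.0 | 73 | 3 | 23 |

(standard deviation of a reading: 2 percentage points)



- which of these there is most of at the end, counted by the substrate in it, beta (product / intermediate / substrate)
- which of these there is most of at the end, counted by the substrate in it, delta (product / intermediate / substrate)
- how much there is at the end of the one of these that leads, in percent of the substrate charged: beta
- how much there is at the end of the one of these that leads, in percent of the substrate charged: delta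

**The reach.** Let partner be lost to itself g times as readily as to substrate at equal concentrations, and let E be the equivalents charged. Each substrate consumed then costs 1 + g·c(partner)/c(substrate) of partner. Integrated to the end, this gives (c(substrate) at start / c(substrate) at end)^(g − 1) = 1 + (g − 1)·E.

The symmetric case, g = 1, is the zero of the scale, with e^(−E) of the substrate left. South-west has E at 1.22, which means 29.5% left there, and north 11.1%. The last readings stand above both, so g exceeds 1.

Take the square root of c(substrate) at start over c(substrate) at end, less 1, divided by E. South-west reads 0.510 and north 0.493, level within the scatter. The mean of these two readings is the reach per equivalent, 0.502. At about a half, the value matches the square root used, so g − 1 is near 0.5.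

**Two neighbours.** South-west and north share 0.050 M of substrate, yet 1.80 times the partner gives 1.16 times the product at the last readings. On this reckoning, substrate takes 35.3% of the partner used at the start of south-west, but 23.2% at the start of north, a smaller share.

**Commitment.** Substrate left is 1 / (1 + reach·E)². This gives 67.4% product for beta and 84.1% for delta, and product leads in both. The forecast says product at 68% (63% to 73%) for beta and product at 83% (77% to 89%) for delta, holding that “the mechanism matters little here”.

**Result.** Beta ends with 68.6% of product and delta with 84.7% of product.

    substrate + coupling partner → intermediate + by-product (k = 0.186 M⁻¹ s⁻¹)
    intermediate → product (k = 0.208 s⁻¹)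
    2 coupling partner → homo dimer (k = 0.132 M⁻¹ s⁻¹)

**Heavier substrate.** Beta keeps 0.11% of its partner and 31% of its substrate at the end: partner is the limiting reagent there, at 1.50 equivalents. A neighbour of beta charged with 0.20 M of substrate has 0.375 equiv of partner, and the reach puts its product at 29.2%. That flask gives 29.4%, with 0% of its partner left. Its leader is substrate, at 70.6%.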